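The north run halves its target every 5.00 h and the north-east run every 8.18 h, a faster loss with 0.44 mM of catalyst than with 0.28 mM, read after the substrate is down to 0 % and 1 %, and that comparison is where I begin on the quick number you asked for.

| setting | north-east | north | flask |
|---|---|---|---|
| substrate | 10 mM | 10 mM | 10 mM |
| gas phase | 2.2 mM (held) | 2.2 mM (held) | 2.2 mM (held) |
| catalyst | 0.28 mM | 0.44 mM | 0.20 mM |
| remark | run made earlier | run made earlier |  |
| time |  |  | 20 h |

| run | time / h | target / % | substrate / % |
|---|---|---|---|
| north-east | 2.00 | 29 | 69 |
| north-east | 6.00 | 59 | 14 |
| north-east | 12.0 | 46 | 2 |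
| north-east | 15.0 | 35 | 1 |
| north-east | 25.0 | 15 | 0 |
| north | 5.00 | 54 | 17 |
| north | 10.0 | 36 | 0 |
| north | 15.0 | 20 | 0 |
| north | 20.0 | 9 | 0 |
| north | 25.0 | 7 | 1 |

(standard deviation of a reading: 1.5 percentage points)

- target at 20 h, in percent of the substrate charged
- the change that raises the amount of target at 20 h, in percent of the substrate charged most ("none" if none brings more than 2 percentage points) (autumn / dusk / spring / none)
- amount of target at 20 h, in percent of the substrate charged, after autumn

- autumn: doubling the saturation concentration of gas phase, all else as stated
- dusk: doubling the transfer coefficient of the gas phase, all else as stated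
- spring: doubling the amount of catalyst, all else as stated

- the analysis behind the earlier runs scatters by 1.5 percentage points, standard deviation
- at the start none of the gas phase is in solution

Half-life times catalyst comes to 7.92 M·s in the north run and 8.25 M·s in the north-east run, which I take as equal within the scatter, so I treat the loss of target at fixed catalyst as pseudo-first-order, with a rate in proportion to catalyst, and keep the mean, L = 8.08 M·s. For the flask this gives 11.2 h, the half-life of target, τ = L/[catalyst], and spring shortens it to 5.60 h.

The north-east run read 35 % at 15.0 h, and the flask reaches the same catalyst times time at 21.0 h, so my rough figure, running τ back 1.00 h to 20 h, is 37.2 %. The forecast, which differs slightly, says 38 %, best change none, and 13 % after autumn, holding that “Autumn probably speeds overreaction too, if the gas drives that step”.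

The flask gives 34.9 % at 20 h, the best change is none, and autumn gives 31.9 % against the forecast's 13 %, with this scheme behind the numbers:

    substrate + target → side product (k = 8.90 × 10⁻⁴ M⁻¹ s⁻¹)
    substrate + dissolved gas + catalyst → catalyst + target (k = 320 M⁻² s⁻¹)
    gas phase ⇌ dissolved gas, rate k3*(csat - [dissolved gas]) (kL = 3.30 × 10⁻⁴ s⁻¹)
    catalyst + target → catalyst + over-reaction product (k = 0.0860 M⁻¹ s⁻¹)

The step from target to over-reaction product holds catalyst and target, with no dissolved gas in it. With the substrate of the flask at 0.0290 % at 20 h, I run τ on from 34.9 % for the 52.0 h to the same flask left until 3.0 d, which reckons 1.40 %, and that flask holds 1.40 % of target.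

The data stem from a simulated flask for substances that don't exist.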